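## Structural features

Aspergimarin C is a 3,4-dihydroisocoumarin: a δ-lactone ring (C1(=O), O2, C3, C4) fused along C4a–C8a to a benzene ring with hydroxyls at C5 and C8. This is a hydroquinone whose C8 hydroxyl sits peri to the lactone carbonyl. C3 (R) carries the saturated chain C1'–C4', and C4' (S, a methyl carbinol) is esterified by (R)-mevalonic acid, which adds a tertiary carbinol and a primary hydroxyl. No two stereocentres are adjacent: C3 and C4' are separated by three methylenes and the mevalonate centre lies beyond an ester, so none can control another and each is best bought. The fragile groups are the hydroquinone, its electrophilic acylquinone (which can enolise through C4), and the mevalonate monoester, whose free 5-hydroxyl can close to mevalonolactone and expel the C4' alcohol under acid or base. The real difficulty is the arene, with four contiguous substituents (alkyl at C4a, carboxyl at C8a, para oxygens at C5 and C8) that must be placed in order and unmasked under conditions the mevalonate survives. The key step uses the fact that the lactone is an ester between the aryl carboxyl C1 and the C3 oxygen and that the oxygens are para. A 3-methoxyfuran-2-carboxylate of a homopropargylic alcohol then holds every ring atom: furan C2, C3, C4, C5 become C8a, C8, C7, C6, the alkyne carbons become C4a and C5, the furan oxygen becomes the C5 oxygen and the furoate carbonyl is C1.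

## Logic of the disconnections

24 ⇒ 23. The two acetal C–O bonds that the last step breaks are restored, tying the mevalonate hydroxyls into a dioxane. This hides every aliphatic hydroxyl upstream, so nothing can lactonise or add to an activated alkyne or a quinone. The demand is a final hydrolysis in acid weak enough to leave the 5-hydroxy ester and the hydroquinone alone.

23 ⇒ 21 (through 22). The C8 hydroxyl is traced back to its methyl ether (O–CH3 bond), with quinone 22 as the transient link. The reason is that the ring-forming step delivers the two oxygens differentiated, free at C5 and methylated at C8, and a 4-methoxyphenol is the most easily oxidised form of a protected hydroquinone. The demand is that 22 is reduced in the flask in which it forms.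

21 ⇒ 19 (through 20). Three bonds are cut: C4a–C8a, C5–C6 and C5–O. Both rings disappear and a bicyclic tetrasubstituted arene becomes the diester of an acyclic alkynediol with a furan acid, all in the right oxidation state. The demand is a catalyst-only cascade in which furan C2 attacks the internal alkyne carbon and the opened furan recloses as the benzene ring with oxygen on C5.

19 ⇒ 15 + 18. The ester C(=O)–O bond at the C4' oxygen is cut. The mevalonate is attached before any phenol exists, so no hydroxyl competes later, and the route becomes convergent. The demand is acylation of a secondary alcohol by a β-alkoxy acid without elimination.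

18 ⇒ 17 ⇒ 16. The acid is traced through its methyl ester to the lactone, which supplies the tertiary stereocentre. The demand is opening of a six-membered lactone against its ring-closing tendency, met by trapping the diol as the acetal.

15 ⇒ 14 ⇒ 13 + 4. The furoate C(=O)–O bond is cut after a silyl group is put back on the C4' oxygen. The silyl ether is what distinguishes the two secondary carbinols, and the C3–O bond is never broken, so C3 keeps its configuration. The demand is an esterification and a desilylation that leave the alkyne and the enol ether intact.

4 ⇒ 2 (through 3) ⇒ 1. The C2–carboxyl bond and then the C3–OMe bond of the furan are cut. This gives a carboxylation of the C2 anion, which the adjacent methoxy and the ring oxygen both direct, and a copper-mediated methoxylation of the bromide.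

13 ⇒ 12. The C4–C4a bond (propargylic CH2 to alkyne) is cut to a terminal epoxide and acetylide. The alkyne arrives unprotected, and the demand is attack at the CH2 terminus only.

12 ⇒ 11 ⇒ 10 + 9, with 10 from 8. The epoxide is reopened to the chlorohydrin and the C1'–C2' bond is cut, leaving a three-carbon electrophile that carries C3 and a four-carbon nucleophile that carries C4'. Compound 9 must have the R configuration because the chain is attached first and the alkyne second; the opposite order would need its enantiomer. The demand is copper-catalysed attack at the ring CH2 and not at C–Cl.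

8 ⇒ 7 ⇒ 6 ⇒ 5. These are functional-group changes only: bromide from tosylate, silyl ether from alcohol, primary tosylate from the diol. The demand is selective sulfonylation of the primary hydroxyl.

## Other disconnections considered

Alternative 1: Dithiane linchpin at C2'.
- **Cut:** the two bonds flanking C2' (C1'–C2' and C2'–C3'), so the chain becomes a one-carbon linchpin between two epoxides.
- **Forward step:** the lithio derivative of silyl dithiane A2 would open (S)-propylene oxide A3, a 1,4-Brook shift would move silicon to the new alkoxide, and the regenerated carbanion would open aryl epoxide A4 to give A1.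
- **In favour:** three components join in one flask, and both carbinol centres come from chiral-pool epoxides. The two oxygens emerge already differentiated (C4'–O silylated, C3–OH free); the chosen plan needs a separate silylation and desilylation for this, so alternative 1 is the better on that point. Its key step is also a known reaction type, which the chosen key step is not.
- **Against:** A4 must first be made enantiopure. Its benzylic CH2 between arene and epoxide is acidic toward the dithiane anion, so deprotonation and collapse of the epoxide would compete with substitution. Sulfur must later be removed with Raney Ni, in addition to lactonisation, desilylation, esterification and removal of two O-methyl groups.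
- **Comparison:** the arene is bought, not built, and ends as a 1,4-dimethoxybenzene, which needs a stronger oxidant than the 4-methoxyphenol of the chosen plan; the same kind of quinone is crossed, so the endgame is about equal. The mechanism is ionic and well understood. The longest line is estimated at no shorter than the chosen one once A4 is counted.

Alternative 2: Asymmetric allylic lactonisation, then metathesis.
- **Cut:** the lactone C3–O2 bond, and the chain at C1'–C2' as an alkene.
- **Forward step:** Pd2(dba)3 (zerovalent palladium) with the chiral diaminocyclohexane bis(2-diphenylphosphinobenzamide) ligand would ionise allylic acetate A6, and the ortho carboxylate would attack the inner allyl terminus to give vinyl lactone A5. Cross-metathesis with alkene A7 (second-generation Grubbs catalyst) and hydrogenation would then lead to A8.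
- **In favour:** it is catalytic, modular and made of known reaction types. It is probably the shortest of all the plans (roughly nine or ten steps in the longest line), which is better than the chosen plan on step economy.
- **Against:** C3 would rest on catalyst control with a weak, reversible carboxylate nucleophile, and A5 is itself an allylic ester that the catalyst could re-ionise. Any shortfall in enantiopurity becomes a remote diastereomer that is hard to remove, since C4' is fixed independently. The branched, oxygen-substituted vinyl group is a reluctant metathesis partner, and the hydrogenation must not cleave the allylic C3–O bond.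
- **Comparison:** stereochemical security is lower than with the purchased C3 of the chosen plan. Mechanistic precedent is better, and the endgame (two methyl ethers) is equal or slightly worse.

Alternative 3: Catellani alkylation–carbonylation.
- **Cut:** C4–C4a, C8a–C1 and C1–O2; the arene is bought complete and the lactone is built on it.
- **Forward step:** under Pd(OAc)2, a triarylphosphine, norbornene and Cs2CO3, aryl iodide A9 would add to zerovalent palladium. The norbornene relay would bring palladium to the free ortho position, epoxide A10 (identical with 12) would alkylate there through a tetravalent palladium intermediate, and after norbornene extrusion the ipso carbon would take up CO and the alkoxide to give A8.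
- **In favour:** it uses the same epoxide that the chosen route passes through and forms three bonds and the lactone in one step from a catalogue arene. The methoxy group ortho to iodine meets the ortho-substituent requirement. It would shorten the longest line by about two steps, so it is better on step economy; the stereocentres come from the same sources, so that point is equal.
- **Against:** CO binds zerovalent palladium and can insert before the relay starts, while too little CO lets the alkoxide close directly onto the ipso carbon to a dihydrobenzofuran. The electron-rich iodide slows oxidative addition. The outcome therefore depends on a narrow balance of rates among four components, and the arene again ends as two methyl ethers.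
- **Comparison:** each elementary step is of a known type, so precedent is equal to or better than for the gold cascade. The chosen plan keeps one distinct merit: arene, lactone and differentiated oxygens arise together by an isomerisation that needs only a catalyst, from a precursor assembled by ordinary esterifications.

Key step: step 14

Remark: 19 and 21 map onto 24 atom for atom with all three stereocentres in the required sense (C3 R, C4' S, mevalonate R), so no structural correction is needed; the refinements concern how 19 is reached (silyl differentiation of the two carbinols, alkyne introduced unprotected) and how 21 is unmasked.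

Remark: (R)-epichlorohydrin is used because the chain nucleophile is added before the acetylide; this order gives the same (R)-carbinol as the enantiomer would with the nucleophiles reversed, and it saves an alkyne deprotection.

## Route

Step 1
Reactants: 1 3-bromofuran
Product: 2 3-methoxyfuran
Conditions: NaOMe, CuBr (10 mol%), MeOH/NMP, 110 °C
Reagents that add atoms: sodium methoxide, [Na+].[O-]C
Why: Ullmann-type copper-catalysed substitution of an unactivated heteroaryl bromide by methoxide; the volatile ether is carried on as a dried ethereal concentrate.

Step 2
Reactants: 2 3-methoxyfuran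
Product: 4 3-methoxyfuran-2-carboxylic acid, via 2-lithio-3-methoxyfuran 3 (not isolated)
Conditions: n-BuLi, THF, −78 → 0 °C; CO2, −78 °C; 1 M HCl, 0 °C
Reagents that add atoms: carbon dioxide, O=C=O
Why: Directed lithiation: C2 is both an α-position of the furan and ortho to the methoxy group, so deprotonation should occur there only; carboxylation of 3 installs the future C1 at the acid oxidation level.

Step 3
Reactants: 5 (S)-butane-1,3-diol
Product: 6 (3S)-3-hydroxybutyl 4-methylbenzenesulfonate
Conditions: TsCl (1.0 equiv), Et3N, CH2Cl2, −20 → 0 °C
Reagents that add atoms: 4-methylbenzenesulfonyl chloride, Cc1ccc(cc1)S(=O)(=O)Cl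
Why: Sulfonylation should be selective for the primary hydroxyl of the 1,3-diol at low temperature with one equivalent of reagent; the stereocentre is untouched.

Step 4
Reactants: 6 (3S)-3-hydroxybutyl 4-methylbenzenesulfonate
Product: 7 (3S)-3-[(tert-butyldimethylsilyl)oxy]butyl 4-methylbenzenesulfonate
Conditions: TBSCl, imidazole, CH2Cl2, 23 °C
Reagents that add atoms: tert-butyldimethylsilyl chloride, CC(C)(C)[Si](C)(C)Cl
Why: Standard silylation of the secondary hydroxyl; this silyl ether later distinguishes the two secondary carbinols of the chain.

Step 5
Reactants: 7 (3S)-3-[(tert-butyldimethylsilyl)oxy]butyl 4-methylbenzenesulfonate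
Product: 8 [(2S)-4-bromobutan-2-yl]oxy(tert-butyl)dimethylsilane
Conditions: LiBr, acetone, 56 °C
Reagents that add atoms: lithium bromide, [Li+].[Br-]
Why: Finkelstein-type SN2 displacement of the primary tosylate by bromide gives a halide suited to magnesium insertion.

Step 6
Reactants: 8 [(2S)-4-bromobutan-2-yl]oxy(tert-butyl)dimethylsilane; 9 (R)-epichlorohydrin [(2R)-2-(chloromethyl)oxirane]
Product: 11 (2R,6S)-6-[(tert-butyldimethylsilyl)oxy]-1-chloroheptan-2-ol, via Grignard reagent 10 (not isolated)
Conditions: Mg, THF, 40 °C; then CuI (10 mol%), 9, THF, −40 → −20 °C; aq NH4Cl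
Reagents that add atoms: none
Why: Copper-catalysed (cuprate-type) SN2 opening of the epoxide by 10 at the unsubstituted ring carbon should be faster than attack at C–Cl and forms C1'–C2'; the stereocentre of 9 is not a reaction site and becomes C3 of the target.

Step 7
Reactants: 11 (2R,6S)-6-[(tert-butyldimethylsilyl)oxy]-1-chloroheptan-2-ol
Product: 12 tert-butyldimethyl{[(2S)-5-[(2R)-oxiran-2-yl]pentan-2-yl]oxy}silane
Conditions: K2CO3, MeOH, 0 → 23 °C
Reagents that add atoms: none
Why: Intramolecular Williamson etherification: the alkoxide displaces the primary chloride, so the carbinol carbon keeps its configuration and the new epoxide CH2 is the future C4.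

Step 8
Reactants: 12 tert-butyldimethyl{[(2S)-5-[(2R)-oxiran-2-yl]pentan-2-yl]oxy}silane
Product: 13 (4R,8S)-8-[(tert-butyldimethylsilyl)oxy]non-1-yn-4-ol
Conditions: LiC≡CH·H2NCH2CH2NH2, DMSO, 0 → 23 °C; aq NH4Cl
Reagents that add atoms: lithium acetylide ethylenediamine complex, [Li+].[C-]#C.NCCN
Why: SN2 opening of the terminal epoxide at CH2 by acetylide in a dipolar aprotic solvent should give the homopropargylic alcohol with the alkyne already free; the silyl ether tolerates the conditions and the carbinol carbon is not attacked.

Step 9
Reactants: 13 (4R,8S)-8-[(tert-butyldimethylsilyl)oxy]non-1-yn-4-ol; 4 3-methoxyfuran-2-carboxylic acid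
Product: 14 (4R,8S)-8-[(tert-butyldimethylsilyl)oxy]non-1-yn-4-yl 3-methoxyfuran-2-carboxylate
Conditions: iPrN=C=NiPr (DIC), DMAP (20 mol%), CH2Cl2, 0 → 23 °C
Reagents that add atoms: none
Why: Steglich esterification (carbodiimide activation, acyl transfer through DMAP); the C–O bond of the carbinol is not broken, so the future C3 keeps its R configuration.

Step 10
Reactants: 14 (4R,8S)-8-[(tert-butyldimethylsilyl)oxy]non-1-yn-4-yl 3-methoxyfuran-2-carboxylate
Product: 15 (4R,8S)-8-hydroxynon-1-yn-4-yl 3-methoxyfuran-2-carboxylate
Conditions: HF·pyridine, pyridine/THF, 0 → 23 °C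
Reagents that add atoms: none
Why: Buffered fluoride desilylation should leave the furoate, the enol ether and the alkyne alone; the 1,5-relationship of ester and hydroxyl rules out acyl migration.

Step 11
Reactants: 16 (R)-mevalonolactone [(4R)-4-hydroxy-4-methyloxan-2-one]
Product: 17 methyl 2-[(4R)-2,2,4-trimethyl-1,3-dioxan-4-yl]acetate
Conditions: (MeO)2CMe2 (solvent), MeOH (2 equiv), TsOH·H2O (5 mol%), 23 °C; Et3N quench
Reagents that add atoms: methanol, CO; 2,2-dimethoxypropane, COC(C)(C)OC
Why: Acid-catalysed methanolysis of the lactone is reversible, and ketalisation of the released 1,3-diol by the large excess of 2,2-dimethoxypropane should pull it to the open ester (lactone-opening transacetalisation); no bond to the tertiary stereocentre is broken.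

Step 12
Reactants: 17 methyl 2-[(4R)-2,2,4-trimethyl-1,3-dioxan-4-yl]acetate
Product: 18 2-[(4R)-2,2,4-trimethyl-1,3-dioxan-4-yl]acetic acid
Conditions: LiOH, THF/H2O, 0 → 23 °C; 1 M HCl to pH 5, 0 °C, immediate extraction
Reagents that add atoms: lithium hydroxide, [Li+].[OH-]
Why: Saponification of the methyl ester; the acetal is stable to base, and brief cold acidification to pH 5 should keep the strained acetonide on the free acid, which is used at once.

Step 13
Reactants: 15 (4R,8S)-8-hydroxynon-1-yn-4-yl 3-methoxyfuran-2-carboxylate; 18 2-[(4R)-2,2,4-trimethyl-1,3-dioxan-4-yl]acetic acid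
Product: 19 (4R,8S)-8-({[(4R)-2,2,4-trimethyl-1,3-dioxan-4-yl]acetyl}oxy)non-1-yn-4-yl 3-methoxyfuran-2-carboxylate
Conditions: iPrN=C=NiPr (DIC), DMAP (20 mol%), CH2Cl2, 0 → 23 °C
Reagents that add atoms: none
Why: Second Steglich esterification, now at the only free hydroxyl; attaching the mevalonate before the arene exists avoids any later competition between a phenol and the C4' alcohol.

Step 14
Reactants: 19 (4R,8S)-8-({[(4R)-2,2,4-trimethyl-1,3-dioxan-4-yl]acetyl}oxy)non-1-yn-4-yl 3-methoxyfuran-2-carboxylate
Product: 21 (2S)-5-[(3R)-5-hydroxy-8-methoxy-1-oxo-3,4-dihydro-1H-isochromen-3-yl]pentan-2-yl [(4R)-2,2,4-trimethyl-1,3-dioxan-4-yl]acetate, via oxepine tautomer 20 (not isolated)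
Conditions: Ph3PAuNTf2 (5 mol%), 4 Å MS, CH2Cl2 (0.02 M), 23 → 40 °C
Reagents that add atoms: none
Why: Proposed new method: Ph3PAuNTf2, a cationic monovalent gold π-acid, should bind the terminal alkyne of 19, and furan C2 (an α-carbon of the furan and the β-carbon of the 3-methoxy enol ether) should add to the internal alkyne carbon through the s-cis ester conformer, a 6-exo-dig closure that makes C8a–C4a and the lactone ring and leaves a cation shared by the methoxy-bearing carbon and the furan oxygen. Heterolysis of the furan C2–O bond then unravels the ring to a dienal gold carbene whose aldehyde oxygen (the former furan oxygen) adds to the carbene carbon to give oxepine 20; its 6π disrotatory electrocyclisation to the C5–C6 arene oxide closes the carbocycle (C5–C6, with C5–O already in place), and opening of that oxide with loss of the former alkyne proton gives phenol 21. The closest known reaction type is the gold-catalysed intramolecular furan–yne phenol synthesis (Hashmi phenol synthesis), established for furans tied to the alkyne by CH2–X–CH2 chains; an ester tether that ends as a lactone and a 2-furoate carrying a 3-alkoxy donor lie outside it. No stereocentre is created, and C3, which is neither next to a cation nor α to a carbonyl at any stage, keeps its R configuration. Exo attack is secured by Markovnikov polarisation of the terminal alkyne and the six-membered transition state; attack by the ester carbonyl oxygen instead of furan C2 is reversible and has no exit without water, hence the molecular sieves. The arene oxide should open at C6–O because the resulting arenium ion places charge on C8, where the methoxy group takes it up, whereas C5–O cleavage would place charge on C8a next to the lactone carbonyl; the oxygen therefore stays on C5. High dilution disfavours intermolecular hydroarylation at the free furan C5, and the neutral, non-protic catalyst should leave the acetonide and both esters untouched.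

Step 15
Reactants: 21 (2S)-5-[(3R)-5-hydroxy-8-methoxy-1-oxo-3,4-dihydro-1H-isochromen-3-yl]pentan-2-yl [(4R)-2,2,4-trimethyl-1,3-dioxan-4-yl]acetate
Product: 23 (2S)-5-[(3R)-5,8-dihydroxy-1-oxo-3,4-dihydro-1H-isochromen-3-yl]pentan-2-yl [(4R)-2,2,4-trimethyl-1,3-dioxan-4-yl]acetate, via quinone 22 (not isolated)
Conditions: PhI(OAc)2 (1.1 equiv), MeCN/H2O (4:1), 0 °C; then aq Na2S2O4, EtOAc, 0 → 23 °C
Reagents that add atoms: water, O
Why: Oxidative demethylation of a 4-methoxyphenol by a trivalent iodine reagent: water adds at C8 and methanol leaves to give acylquinone 22, which dithionite should reduce in the same flask before it can add nucleophiles or enolise through C4; the weakly acidic medium should spare the esters, and any acetal lost here converges in step 16.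

Step 16
Reactants: 23 (2S)-5-[(3R)-5,8-dihydroxy-1-oxo-3,4-dihydro-1H-isochromen-3-yl]pentan-2-yl [(4R)-2,2,4-trimethyl-1,3-dioxan-4-yl]acetate
Product: 24 aspergimarin C [(2S)-5-[(3R)-5,8-dihydroxy-1-oxo-3,4-dihydro-1H-isochromen-3-yl]pentan-2-yl (3R)-3,5-dihydroxy-3-methylpentanoate]
Conditions: AcOH/THF/H2O (3:1:1), 23 °C, argon
Reagents that add atoms: none
Why: Acid-catalysed hydrolysis of a strained 1,3-dioxane acetonide under conditions too mild to trigger lactonisation of the freed 5-hydroxy ester or hydrolysis of either ester; no stereocentre is involved.

## Compound list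

1 | 3-bromofuran | Brc1ccoc1 | starting material
2 | 3-methoxyfuran | COc1ccoc1 | intermediate
3 | 2-lithio-3-methoxyfuran | [Li]c1occc1OC | intermediate (not isolated)
4 | 3-methoxyfuran-2-carboxylic acid | COc1ccoc1C(=O)O | intermediate
5 | (S)-butane-1,3-diol | C[C@@H](CCO)O | starting material
6 | (3S)-3-hydroxybutyl 4-methylbenzenesulfonate | C[C@@H](CCOS(=O)(=O)c1ccc(C)cc1)O | intermediate
7 | (3S)-3-[(tert-butyldimethylsilyl)oxy]butyl 4-methylbenzenesulfonate | C[C@@H](CCOS(=O)(=O)c1ccc(C)cc1)O[Si](C)(C)C(C)(C)C | intermediate
8 | [(2S)-4-bromobutan-2-yl]oxy(tert-butyl)dimethylsilane | C[C@@H](CCBr)O[Si](C)(C)C(C)(C)C | intermediate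
9 | (R)-epichlorohydrin, (2R)-2-(chloromethyl)oxirane | ClC[C@H]1CO1 | starting material
10 | [(3S)-3-[(tert-butyldimethylsilyl)oxy]butyl]magnesium bromide | C[C@@H](CC[Mg]Br)O[Si](C)(C)C(C)(C)C | intermediate (not isolated)
11 | (2R,6S)-6-[(tert-butyldimethylsilyl)oxy]-1-chloroheptan-2-ol | C[C@@H](CCC[C@@H](O)CCl)O[Si](C)(C)C(C)(C)C | intermediate
12 | tert-butyldimethyl{[(2S)-5-[(2R)-oxiran-2-yl]pentan-2-yl]oxy}silane | C[C@@H](CCC[C@@H]1CO1)O[Si](C)(C)C(C)(C)C | intermediate
13 | (4R,8S)-8-[(tert-butyldimethylsilyl)oxy]non-1-yn-4-ol | C[C@@H](CCC[C@@H](O)CC#C)O[Si](C)(C)C(C)(C)C | intermediate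
14 | (4R,8S)-8-[(tert-butyldimethylsilyl)oxy]non-1-yn-4-yl 3-methoxyfuran-2-carboxylate | C[C@@H](CCC[C@@H](OC(=O)c1occc1OC)CC#C)O[Si](C)(C)C(C)(C)C | intermediate
15 | (4R,8S)-8-hydroxynon-1-yn-4-yl 3-methoxyfuran-2-carboxylate | C[C@@H](CCC[C@@H](OC(=O)c1occc1OC)CC#C)O | intermediate
16 | (R)-mevalonolactone, (4R)-4-hydroxy-4-methyloxan-2-one | C[C@@]1(O)CCOC(=O)C1 | starting material
17 | methyl 2-[(4R)-2,2,4-trimethyl-1,3-dioxan-4-yl]acetate | COC(=O)C[C@@]1(C)CCOC(C)(C)O1 | intermediate
18 | 2-[(4R)-2,2,4-trimethyl-1,3-dioxan-4-yl]acetic acid | OC(=O)C[C@@]1(C)CCOC(C)(C)O1 | intermediate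
19 | (4R,8S)-8-({[(4R)-2,2,4-trimethyl-1,3-dioxan-4-yl]acetyl}oxy)non-1-yn-4-yl 3-methoxyfuran-2-carboxylate (key-step precursor) | C[C@@H](CCC[C@@H](OC(=O)c1occc1OC)CC#C)OC(=O)C[C@@]2(C)CCOC(C)(C)O2 | intermediate
20 | oxepine valence tautomer of the C5–C6 arene oxide of 21 (oxygen bridging C5 and C6; double bonds C4a=C5, C6=C7, C8=C8a; 8-methoxy; lactone and side chain as in 21) | C[C@@H](CCC[C@@H]1CC2=COC=CC(OC)=C2C(=O)O1)OC(=O)C[C@@]3(C)CCOC(C)(C)O3 | intermediate (not isolated)
21 | (2S)-5-[(3R)-5-hydroxy-8-methoxy-1-oxo-3,4-dihydro-1H-isochromen-3-yl]pentan-2-yl [(4R)-2,2,4-trimethyl-1,3-dioxan-4-yl]acetate (8-O-methyl aspergimarin C acetonide) | C[C@@H](CCC[C@@H]1Cc2c(O)ccc(OC)c2C(=O)O1)OC(=O)C[C@@]3(C)CCOC(C)(C)O3 | intermediate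
22 | (2S)-5-[(3R)-1,5,8-trioxo-3,4,5,8-tetrahydro-1H-isochromen-3-yl]pentan-2-yl [(4R)-2,2,4-trimethyl-1,3-dioxan-4-yl]acetate (quinone) | C[C@@H](CCC[C@@H]1CC2=C(C(=O)C=CC2=O)C(=O)O1)OC(=O)C[C@@]3(C)CCOC(C)(C)O3 | intermediate (not isolated)
23 | (2S)-5-[(3R)-5,8-dihydroxy-1-oxo-3,4-dihydro-1H-isochromen-3-yl]pentan-2-yl [(4R)-2,2,4-trimethyl-1,3-dioxan-4-yl]acetate | C[C@@H](CCC[C@@H]1Cc2c(O)ccc(O)c2C(=O)O1)OC(=O)C[C@@]3(C)CCOC(C)(C)O3 | intermediate
24 | aspergimarin C, (2S)-5-[(3R)-5,8-dihydroxy-1-oxo-3,4-dihydro-1H-isochromen-3-yl]pentan-2-yl (3R)-3,5-dihydroxy-3-methylpentanoate | C[C@@H](CCC[C@@H]1Cc2c(O)ccc(O)c2C(=O)O1)OC(=O)C[C@](C)(O)CCO | target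

## Step count and least certain steps

Total: 16 steps. Longest linear sequence: 12 steps (5 to 24 through steps 3–10 and 13–16); the furan acid (steps 1–2) and the mevalonate acid (steps 11–12) are two-step side branches.

**Step 14 (key step, proposed new method).**
- **What may go wrong:** carbon–carbon bond formation may be slow or fail, because the ester must leave its preferred s-trans conformation and the furoate is a deactivated furan. That leaves time for hydration of the activated alkyne by adventitious water, intermolecular hydroarylation through furan C5, catalyst deactivation as a gold acetylide, or acid-induced loss of the acetonide.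
- **Fallback (known chemistry):** sets out from 12 and returns at 23 by way of 22.
 - N,N-Diethyl-2,5-dimethoxybenzamide F1 is lithiated with s-BuLi/TMEDA (THF, −78 °C) at the position flanked by the amide and a methoxy group (directed ortho-metalation). The aryllithium opens 12 at its CH2 terminus in the presence of BF3·OEt2 to give N,N-diethyl-2-[(2R,6S)-6-(tert-butyldimethylsilyloxy)-2-hydroxyheptyl]-3,6-dimethoxybenzamide F2.
 - Warm aqueous HCl in THF should lactonise F2 with loss of the amine and remove the silyl group, giving (3R)-3-[(4S)-4-hydroxypentyl]-5,8-dimethoxyisochroman-1-one F3.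
 - Steglich esterification of F3 with 18 gives (2S)-5-[(3R)-5,8-dimethoxy-1-oxoisochroman-3-yl]pentan-2-yl [(4R)-2,2,4-trimethyl-1,3-dioxan-4-yl]acetate F4.
 - (NH4)2Ce(NO3)6 in MeCN/H2O at 0 °C oxidises the 1,4-dimethoxyarene of F4 to 22, which is reduced with Na2S2O4 as in step 15 to 23.

**Step 15.**
- **What may go wrong:** conjugate addition of water or acetate to the acylquinone, or its enolisation through C4 toward a quinone methide (and from there loss of the C3 stereocentre), before the reduction catches it; over-oxidation is also possible.
- **Fallback:** sets out from 21 and returns at 24. BCl3 in CH2Cl2 at −78 °C binds the lactone carbonyl and the peri methoxy oxygen and cleaves the O–CH3 bond (chelation-controlled dealkylation). The same Lewis acid opens the acetonide, and a mild aqueous work-up hydrolyses the borates to 24 without any quinone. This fallback makes no new compound (entry F0).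

**Step 12.**
- **What may go wrong:** loss of the strained acetonide during acidification, followed by lactonisation back to 16.
- **Fallback:** sets out from 16 and returns at 18.
 - 16 is opened with one equivalent of KOH and the potassium carboxylate is alkylated with BnBr in DMF to give benzyl (3R)-3,5-dihydroxy-3-methylpentanoate F5.
 - 2-Methoxypropene with catalytic pyridinium 4-toluenesulfonate (CH2Cl2, 0 °C) ketalises the diol irreversibly to benzyl 2-[(4R)-2,2,4-trimethyl-1,3-dioxan-4-yl]acetate F6.
 - Hydrogenolysis (H2, Pd/C, EtOAc) then liberates 18 without any aqueous acid.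

**Step 1.**
- **What may go wrong:** incomplete substitution, copper-promoted hydrodebromination, and loss of the volatile ether on isolation.
- **Fallback:** sets out from 1 and returns at 4. LiN(iPr)2 (THF, −78 °C) deprotonates 1 at C2 and CO2 gives 3-bromofuran-2-carboxylic acid F7, a non-volatile solid. NaOMe with catalytic CuBr in MeOH/DMF then replaces the bromide, assisted by the neighbouring carboxylate (Ullmann-type substitution of an ortho-halo acid), to give 4.

## Further compounds

F1 | step 14 | N,N-diethyl-2,5-dimethoxybenzamide | CCN(CC)C(=O)c1cc(OC)ccc1OC
F2 | step 14 | N,N-diethyl-2-[(2R,6S)-6-(tert-butyldimethylsilyloxy)-2-hydroxyheptyl]-3,6-dimethoxybenzamide | C[C@@H](CCC[C@@H](O)Cc1c(OC)ccc(OC)c1C(=O)N(CC)CC)O[Si](C)(C)C(C)(C)C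
F3 | step 14 | (3R)-3-[(4S)-4-hydroxypentyl]-5,8-dimethoxyisochroman-1-one | C[C@@H](CCC[C@@H]1Cc2c(OC)ccc(OC)c2C(=O)O1)O
F4 | step 14 | (2S)-5-[(3R)-5,8-dimethoxy-1-oxoisochroman-3-yl]pentan-2-yl [(4R)-2,2,4-trimethyl-1,3-dioxan-4-yl]acetate | C[C@@H](CCC[C@@H]1Cc2c(OC)ccc(OC)c2C(=O)O1)OC(=O)C[C@@]3(C)CCOC(C)(C)O3
F0 | step 15 | none | none
F5 | step 12 | benzyl (3R)-3,5-dihydroxy-3-methylpentanoate | O=C(OCc1ccccc1)C[C@](C)(O)CCO
F6 | step 12 | benzyl 2-[(4R)-2,2,4-trimethyl-1,3-dioxan-4-yl]acetate | O=C(OCc1ccccc1)C[C@@]1(C)CCOC(C)(C)O1
F7 | step 1 | 3-bromofuran-2-carboxylic acid | OC(=O)c1occc1Br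
A1 | alternative 1 | N,N-diethyl-2-[(2S)-3-{2-[(2S)-2-(tert-butyldimethylsilyloxy)propyl]-1,3-dithian-2-yl}-2-hydroxypropyl]-3,6-dimethoxybenzamide | C[C@@H](CC1(C[C@@H](O)Cc2c(OC)ccc(OC)c2C(=O)N(CC)CC)SCCCS1)O[Si](C)(C)C(C)(C)C
A2 | alternative 1 | tert-butyl(1,3-dithian-2-yl)dimethylsilane | CC(C)(C)[Si](C)(C)C1SCCCS1
A3 | alternative 1 | (S)-propylene oxide, (2S)-2-methyloxirane | C[C@H]1CO1
A4 | alternative 1 | N,N-diethyl-3,6-dimethoxy-2-{[(2S)-oxiran-2-yl]methyl}benzamide | C1[C@@H](O1)Cc2c(OC)ccc(OC)c2C(=O)N(CC)CC
A5 | alternative 2 | (3S)-3-ethenyl-5,8-dimethoxyisochroman-1-one | C=C[C@@H]1Cc2c(OC)ccc(OC)c2C(=O)O1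
A6 | alternative 2 | 2-[(2E)-4-(acetyloxy)but-2-en-1-yl]-3,6-dimethoxybenzoic acid | CC(=O)OC/C=C/Cc1c(OC)ccc(OC)c1C(=O)O
A7 | alternative 2 | tert-butyldimethyl{[(2S)-pent-4-en-2-yl]oxy}silane | C[C@@H](CC=C)O[Si](C)(C)C(C)(C)C
A8 | alternative 3 | (3R)-3-[(4S)-4-(tert-butyldimethylsilyloxy)pentyl]-5,8-dimethoxyisochroman-1-one | C[C@@H](CCC[C@@H]1Cc2c(OC)ccc(OC)c2C(=O)O1)O[Si](C)(C)C(C)(C)C
A9 | alternative 3 | 2-iodo-1,4-dimethoxybenzene | COc1ccc(OC)c(I)c1
A10 | alternative 3 | tert-butyldimethyl{[(2S)-5-[(2R)-oxiran-2-yl]pentan-2-yl]oxy}silane (identical with 12) | C[C@@H](CCC[C@@H]1CO1)O[Si](C)(C)C(C)(C)C
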